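**Retrosynthetic overview**
1. The target is read as epicatechin-(4β→8)-catechin-(4α→8)-catechin whose terminal 3-OH carries a (1S)-1-hydroxy-6-oxocyclohex-2-ene-1-carbonyl group. Last disconnections: silyl ethers (HF), the C1–OH of the acyl ring (asymmetric α-hydroxylation of a β-keto ester), and the ester C–O bond (Birch acid of 2-methoxybenzoic acid).
2. Upper interflavan bond: C4 cation of an epicatechin unit onto C8 of a catechin-(4α→8)-catechin dimer (Friedel–Crafts).
3. Key disconnection: ring C of the middle unit is opened at C3–C4 (and O1–C2), giving an o-hydroxybenzhydrol (ring A of the middle unit–CH(OH)–C8 of the terminal catechin) and a cinnamaldehyde (ring B, C2, C3). The 3-formyl group left by the ring closure becomes the 3-OH by Baeyer–Villiger oxidation.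
4. Enabling feature: C4 of the middle unit is a benzhydrylic carbon flanked by two phloroglucinol-type rings (C4a of its own ring A, ortho to the phenolic O1 on C8a, and C8 of ring A of the terminal unit). It therefore ionises readily to a stabilised cation/o-quinone methide next to O1, the same kind of C4 cation that builds interflavan bonds in nature, used here to close ring C.
5. Ring order: the rings of the terminal catechin and the upper epicatechin come from the chiral pool; ring C of the middle unit is formed in the key step on a preformed ring A (phloroglucinaldehyde) and ring B (cinnamaldehyde); the cyclohexenone ring comes from a Birch reduction.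

Key step: step 6

Remark on the chemistry: (+)-catechin and (−)-epicatechin are taken as commercial chiral-pool materials for the terminal and upper units, and the middle unit is built de novo. Benzyl ethers are exchanged for silyl ethers before the hydrogenation-sensitive acyl ring is introduced. The exchange is done in two stages: the six ring A phenols are silylated while the three catechols are masked as boronates, and the catechols are silylated afterwards.

**Step 1**
Reactants: 1 (+)-catechin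
Product: 3 3,5,7,3',4'-penta-O-benzyl-(+)-catechin, via 5,7,3',4'-tetra-O-benzylcatechin 2 (not isolated)
Conditions: BnBr, K2CO3, DMF, rt; then NaH, BnBr, 0 °C → rt
Reagents that add atoms: benzyl bromide, BrCc1ccccc1
Why: Williamson etherification; carbonate benzylates the four phenols, NaH then the less acidic 3-OH, and no stereocentre is touched.

**Step 2**
Reactants: 3 3,5,7,3',4'-penta-O-benzyl-(+)-catechin
Product: 4 8-bromo-3,5,7,3',4'-penta-O-benzyl-(+)-catechin
Conditions: NBS, CH2Cl2, −78 °C → rt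
Reagents that add atoms: N-bromosuccinimide, BrN1C(=O)CCC1=O
Why: Electrophilic aromatic bromination should go to C8, which lies between O1 and one benzyloxy group and is less hindered than C6, as is usual for O-benzylated catechins.

**Step 3**
Reactants: 5 2,4,6-trihydroxybenzaldehyde
Product: 6 4,6-bis(benzyloxy)-2-hydroxybenzaldehyde
Conditions: BnBr (2.05 equiv), K2CO3, DMF, rt
Reagents that add atoms: benzyl bromide, BrCc1ccccc1
Why: Williamson etherification; the remaining ortho-hydroxyl is held in a hydrogen bond to the formyl group and should stay free.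

**Step 4**
Reactants: 7 3,4-bis(benzyloxy)benzaldehyde
Product: 8 (E)-3-[3,4-bis(benzyloxy)phenyl]prop-2-enal
Conditions: Ph3P=CHCHO (1.1 equiv), toluene, 80 °C
Reagents that add atoms: (triphenylphosphoranylidene)acetaldehyde, O=CC=P(c1ccccc1)(c1ccccc1)c1ccccc1
Why: Wittig olefination with a stabilised ylide should give the E enal.

**Step 5**
Reactants: 4 8-bromo-3,5,7,3',4'-penta-O-benzyl-(+)-catechin; 6 4,6-bis(benzyloxy)-2-hydroxybenzaldehyde
Product: 11 [4,6-bis(benzyloxy)-2-hydroxyphenyl](3,5,7,3',4'-penta-O-benzylcatechin-8-yl)methanol (both carbinol epimers; used crude), via 8-lithio-penta-O-benzylcatechin 9 (not isolated), via sodium 3,5-bis(benzyloxy)-2-formylphenoxide 10 (not isolated)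
Conditions: 4, n-BuLi, THF, −78 °C; add 6 pre-treated with NaH (THF, 0 °C); −78 → −20 °C; aq NH4Cl (pH 7)
Reagents that add atoms: none
Why: Bromine–lithium exchange followed by 1,2-addition of the aryllithium to the aldehyde, whose phenol is masked as its phenoxide; this makes the future C4–C8 interflavan bond, and the carbinol configuration is irrelevant because the centre is ionised in step 6.

**Step 6**
Reactants: 11 [4,6-bis(benzyloxy)-2-hydroxyphenyl](3,5,7,3',4'-penta-O-benzylcatechin-8-yl)methanol; 8 (E)-3-[3,4-bis(benzyloxy)phenyl]prop-2-enal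
Product: 13 (2,3-trans-3,4-trans)-5,7-bis(benzyloxy)-2-[3,4-bis(benzyloxy)phenyl]-4-(3,5,7,3',4'-penta-O-benzylcatechin-8-yl)chromane-3-carbaldehyde (2S,3S,4S at the new ring by the sequence rules; same spatial arrangement as a catechin-(4α→8) unit), via catalyst enamine of the oxa-Michael adduct 12 (not isolated)
Conditions: (S)-α,α-diphenylprolinol trimethylsilyl ether (20 mol%), 2-nitrobenzoic acid (20 mol%), CHCl3, 0 °C → rt
Reagents that add atoms: none
Why: The amine condenses with 8 to an iminium ion, the only free hydroxyl of 11 (the phenolic O1–H on ring A of the future middle unit) adds to its β-carbon (oxa-Michael) to give enamine 12, the acid co-catalyst ionises the benzhydrol to a cation/o-quinone-methide-type species stabilised by both tri-oxygenated rings, and the enamine carbon C3 captures C4 before hydrolysis returns the catalyst. The closest known reactions are the aminocatalytic iminium–enamine domino oxa-Michael/Michael and oxa-Michael/1,6-addition syntheses of 2,3,4-trisubstituted chromans and the SN1-type α-alkylation of aldehyde enamines by stabilised benzhydryl cations. Ring C (O1, C2, C3, C4, C4a, C8a) closes by attack of an exocyclic enamine on the trigonal C4, formally 6-endo-trig with respect to the C4=C4a bond of the quinone-methide resonance form. C2 is set by the catalyst, whose diphenyl(silyloxy)methyl group shields one face of the iminium ion (the S antipode is chosen because it should direct O1 to the Si face of the β-carbon, the sense that gives (R)-2-aryl-2H-chromene-3-carbaldehydes in the related oxa-Michael/aldol reaction and corresponds to the 2R arrangement of the target unit); C4 is set in a chair-like transition state with the 2-aryl group and the terminal-unit aryl both equatorial (2,4-cis); C3 is epimerisable through the enamine and should settle with the formyl group equatorial, trans to both aryl groups. The step needs chemoselectivity and enantioface control at C2: O1 is the only unprotected oxygen, so the pyran can form only on ring A of the middle unit, and 8 has no γ-hydrogen, so no dienamine pathway competes; in one operation the step joins the terminal unit, ring A and ring B and creates all three stereocentres of the middle unit.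

**Step 7**
Reactants: 13 (2,3-trans-3,4-trans)-chromane-3-carbaldehyde dimer
Product: 15 5,7,3',4'-tetra-O-benzylcatechin-(4α→8)-3,5,7,3',4'-penta-O-benzylcatechin (upper unit 2R,3S,4S; upper 3-OH free), via upper-unit 3-O-formyl dimer 14 (not isolated)
Conditions: mCPBA, NaHCO3, CH2Cl2, 0 °C; then K2CO3 (cat.), MeOH, 0 °C
Reagents that add atoms: 3-chloroperoxybenzoic acid, OOC(=O)c1cccc(Cl)c1
Why: Baeyer–Villiger oxidation of an α-branched aldehyde, in which the secondary C3 migrates with retention to give the formate, cleaved by mild methanolysis; the 3-OH thus inherits the all-trans configuration set in step 6.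

**Step 8**
Reactants: 16 (−)-epicatechin
Product: 17 5,7,3',4'-tetra-O-benzyl-(−)-epicatechin
Conditions: BnBr, K2CO3, DMF, rt
Reagents that add atoms: benzyl bromide, BrCc1ccccc1
Why: Williamson etherification of the four phenols; the 3-OH is not benzylated under carbonate.

**Step 9**
Reactants: 17 5,7,3',4'-tetra-O-benzyl-(−)-epicatechin
Product: 18 5,7,3',4'-tetra-O-benzyl-4β-(2-ethoxyethoxy)epicatechin (3,4-trans)
Conditions: DDQ, 2-ethoxyethanol, CH2Cl2, rt
Reagents that add atoms: 2-ethoxyethanol, CCOCCO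
Why: DDQ abstracts hydride from the benzylic C4 activated by ring A; the cation is trapped by the alcohol on the face anti to the 3-OH (benzylic oxidation with known precedent on this substrate class).

**Step 10**
Reactants: 15 catechin-(4α→8)-catechin nonabenzyl ether; 18 4β-(2-ethoxyethoxy)epicatechin tetrabenzyl ether
Product: 19 5,7,3',4'-tetra-O-benzylepicatechin-(4β→8)-5,7,3',4'-tetra-O-benzylcatechin-(4α→8)-3,5,7,3',4'-penta-O-benzylcatechin (3-OH of upper and middle units free)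
Conditions: TMSOTf (0.2 equiv), CH2Cl2, −78 °C, slow addition of 18
Reagents that add atoms: none
Why: Lewis-acid Friedel–Crafts coupling through the flavan-4-yl cation; attack anti to the 3-OH of the 2,3-cis unit gives the 4β bond, and C8 of the upper unit of 15 (between O1 and one benzyloxy group) is the most accessible nucleophilic site, as in known dimer-plus-monomer couplings.

**Step 11**
Reactants: 19 trimer diol
Product: 20 the 3-O-triethylsilyl ethers of 19 at the upper and middle units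
Conditions: TESOTf, 2,6-lutidine, CH2Cl2, 0 °C → rt
Reagents that add atoms: triethylsilyl trifluoromethanesulfonate, CC[Si](CC)(CC)OS(=O)(=O)C(F)(F)F
Why: Silyl triflate silylation of the two hindered secondary hydroxyls, so that only the terminal 3-oxygen can be acylated later.

**Step 12**
Reactants: 20 bis-triethylsilyl tridecabenzyl trimer
Product: 21 3-O-triethylsilylepicatechin-(4β→8)-3-O-triethylsilylcatechin-(4α→8)-catechin (twelve phenols and the terminal 3-OH free)
Conditions: H2 (1 atm), Pd(OH)2/C, THF/EtOAc, rt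
Reagents that add atoms: none
Why: Hydrogenolysis of the thirteen benzyl ethers; silyl ethers, interflavan bonds and the pyran rings should survive in a non-protic solvent.

**Step 13**
Reactants: 21 polyphenolic trimer
Product: 22 tris(phenylboronate) of 21, each of the three ring B catechols closed to a 2-phenyl-1,3,2-benzodioxaborole (six ring A phenols and terminal 3-OH free; used crude)
Conditions: PhB(OH)2 (3.0 equiv), 4 Å MS, THF/toluene, rt, argon; filtration, evaporation
Reagents that add atoms: phenylboronic acid, OB(O)c1ccccc1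
Why: Boronic ester formation is reversible and gives a stable five-membered cyclic ester only at the three ortho-dihydroxy rings; the meta-disposed ring A phenols and the lone 3-OH cannot form one, so the catechols are masked selectively (temporary boronate protection of 1,2-diols).

**Step 14**
Reactants: 22 tris(phenylboronate) of 21
Product: 24 hexa-O-tert-butyldimethylsilyl ether of 21 at the six ring A phenols (six catechol hydroxyls plus terminal 3-OH free), via hexa-O-TBS tris(phenylboronate) 23 (not isolated)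
Conditions: TBSCl (6.6 equiv), i-Pr2NEt, DMF, 0 °C → rt, argon; work-up; then pinacol (6 equiv), THF, rt
Reagents that add atoms: tert-butyldimethylsilyl chloride, CC(C)(C)[Si](C)(C)Cl
Why: Silylation of the six ring A phenols in the presence of a boronic ester protecting group, with phenols reacting much faster than the hindered secondary 3-OH; transesterification with pinacol then moves boron to the more stable pinacol ester and should return the free catechols under neutral conditions.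

**Step 15**
Reactants: 24 ring A hexasilyl ether with free catechols
Product: 25 dodeca-O-tert-butyldimethylsilyl ether of 21 at all twelve phenols (terminal 3-OH free)
Conditions: TBSCl (8 equiv), imidazole, DMF, 0 °C → rt, argon
Reagents that add atoms: tert-butyldimethylsilyl chloride, CC(C)(C)[Si](C)(C)Cl
Why: Silylation of the six catechol hydroxyls; phenols silylate much faster than the hindered secondary 3-OH of a catechin unit, the usual selectivity in phenol silylation of flavan-3-ols.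

**Step 16**
Reactants: 26 2-methoxybenzoic acid
Product: 27 2-methoxycyclohexa-2,5-diene-1-carboxylic acid (racemic)
Conditions: Na, NH3(l), THF, −78 °C; NH4Cl; cold acidification to pH 4
Reagents that add atoms: none
Why: Birch reduction of a benzoic acid gives the 1,4-dihydro acid with protonation at C1 and C4, keeping the methyl enol ether as a masked ketone.

**Step 17**
Reactants: 25 dodecasilyl trimer alcohol; 27 2-methoxycyclohexa-2,5-diene-1-carboxylic acid
Product: 28 terminal 3-O-(2-methoxycyclohexa-2,5-diene-1-carbonyl) ester of 25 (epimers at C1 of the acyl ring)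
Conditions: EDC, DMAP, CH2Cl2, 0 °C → rt, argon
Reagents that add atoms: none
Why: Steglich-type esterification of the only free hydroxyl; the C1 configuration of the acyl ring does not matter because it is erased by enolisation and set in step 19.

**Step 18**
Reactants: 28 dienyl ester
Product: 29 terminal 3-O-(6-oxocyclohex-2-ene-1-carbonyl) ester (β-keto ester, in equilibrium with its dienol)
Conditions: oxalic acid, THF/H2O, 0 °C → rt, argon
Reagents that add atoms: water, O
Why: Mild acid hydrolysis of the methyl enol ether (C-protonation, hemiketal, loss of methanol) should spare the aryl silyl ethers, the hindered triethylsilyl ethers and the interflavan bonds.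

**Step 19**
Reactants: 29 β-keto ester
Product: 30 dodeca-O-TBS-bis-O-TES-epicatechin-(4β→8)-catechin-(4α→8)-catechin terminal 3-O-[(1S)-1-hydroxy-6-oxocyclohex-2-ene-1-carboxylate]
Conditions: Ni(ClO4)2·6H2O (10 mol%), (R,R)-4,6-dibenzofurandiyl-2,2'-bis(4-phenyloxazoline) (11 mol%), 2-(phenylsulfonyl)-3-(4-nitrophenyl)oxaziridine (1.2 equiv), 4 Å MS, CH2Cl2, 0 °C
Reagents that add atoms: 2-(phenylsulfonyl)-3-(4-nitrophenyl)oxaziridine, O=S(=O)(c1ccccc1)N1OC1c1ccc(cc1)[N+](=O)[O-]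
Why: Catalytic asymmetric α-hydroxylation of a β-keto ester: the 1,3-dicarbonyl chelates the chiral divalent nickel bis(oxazoline) complex, which exposes one face of the bound dienolate to oxygen transfer at C1, the ligand antipode being chosen to give 1S; keto, enol and double-bond isomers of 29 converge on the same chelate.

**Step 20**
Reactants: 30 fully silylated ester
Product: 31 epicatechin-(4β→8)-catechin-(4α→8)-catechin terminal 3-O-[(1S)-1-hydroxy-6-oxocyclohex-2-ene-1-carboxylate]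
Conditions: HF·pyridine, pyridine, THF, 0 °C → rt; reversed-phase purification
Reagents that add atoms: none
Why: Fluoride-driven cleavage of the twelve aryl and two alkyl silyl ethers under mildly acidic conditions, which should spare the base-labile hydroxy keto ester, the isolated ring alkene and the interflavan bonds.

**Compound list**
1 | (+)-catechin | O[C@H]1Cc2c(O)cc(O)cc2O[C@@H]1c1ccc(O)c(O)c1 | starting material
2 | 5,7,3',4'-tetra-O-benzyl-(+)-catechin | O[C@H]1Cc2c(OCc3ccccc3)cc(OCc3ccccc3)cc2O[C@@H]1c1ccc(OCc2ccccc2)c(OCc2ccccc2)c1 | intermediate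
3 | 3,5,7,3',4'-penta-O-benzyl-(+)-catechin | C(c1ccccc1)O[C@H]1Cc2c(OCc3ccccc3)cc(OCc3ccccc3)cc2O[C@@H]1c1ccc(OCc2ccccc2)c(OCc2ccccc2)c1 | intermediate
4 | 8-bromo-3,5,7,3',4'-penta-O-benzyl-(+)-catechin | C(c1ccccc1)O[C@H]1Cc2c(OCc3ccccc3)cc(OCc3ccccc3)c(Br)c2O[C@@H]1c1ccc(OCc2ccccc2)c(OCc2ccccc2)c1 | intermediate
5 | 2,4,6-trihydroxybenzaldehyde | O=Cc1c(O)cc(O)cc1O | starting material
6 | 4,6-bis(benzyloxy)-2-hydroxybenzaldehyde | O=Cc1c(O)cc(OCc2ccccc2)cc1OCc1ccccc1 | intermediate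
7 | 3,4-bis(benzyloxy)benzaldehyde | O=Cc1ccc(OCc2ccccc2)c(OCc2ccccc2)c1 | starting material
8 | (E)-3-[3,4-bis(benzyloxy)phenyl]prop-2-enal | O=C/C=C/c1ccc(OCc2ccccc2)c(OCc2ccccc2)c1 | intermediate
9 | 8-lithio-3,5,7,3',4'-penta-O-benzylcatechin | C(c1ccccc1)O[C@H]1Cc2c(OCc3ccccc3)cc(OCc3ccccc3)c([Li])c2O[C@@H]1c1ccc(OCc2ccccc2)c(OCc2ccccc2)c1 | intermediate
10 | sodium 3,5-bis(benzyloxy)-2-formylphenoxide | [Na+].[O-]c1cc(OCc2ccccc2)cc(OCc2ccccc2)c1C=O | intermediate
11 | [4,6-bis(benzyloxy)-2-hydroxyphenyl](3,5,7,3',4'-penta-O-benzylcatechin-8-yl)methanol, both carbinol epimers | C(c1ccccc1)O[C@H]1Cc2c(OCc3ccccc3)cc(OCc3ccccc3)c(C(O)c3c(O)cc(OCc4ccccc4)cc3OCc3ccccc3)c2O[C@@H]1c1ccc(OCc2ccccc2)c(OCc2ccccc2)c1 | intermediate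
12 | E-enamine of (S)-α,α-diphenylprolinol trimethylsilyl ether with the 3-aryl-3-aryloxypropanal formed by oxa-Michael addition of 11 to 8 | C(c1ccccc1)O[C@H]1Cc2c(OCc3ccccc3)cc(OCc3ccccc3)c(C(O)c3c(O[C@H](c4ccc(OCc5ccccc5)c(OCc5ccccc5)c4)/C=C/N4CCC[C@H]4C(c4ccccc4)(c4ccccc4)O[Si](C)(C)C)cc(OCc4ccccc4)cc3OCc3ccccc3)c2O[C@@H]1c1ccc(OCc2ccccc2)c(OCc2ccccc2)c1 | intermediate
13 | (2,3-trans-3,4-trans)-5,7-bis(benzyloxy)-2-[3,4-bis(benzyloxy)phenyl]-4-(3,5,7,3',4'-penta-O-benzylcatechin-8-yl)chromane-3-carbaldehyde | C(c1ccccc1)O[C@H]1Cc2c(OCc3ccccc3)cc(OCc3ccccc3)c([C@@H]3c4c(OCc5ccccc5)cc(OCc5ccccc5)cc4O[C@H](c4ccc(OCc5ccccc5)c(OCc5ccccc5)c4)[C@H]3C=O)c2O[C@@H]1c1ccc(OCc2ccccc2)c(OCc2ccccc2)c1 | intermediate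
14 | 3-O-formyl-5,7,3',4'-tetra-O-benzylcatechin-(4α→8)-3,5,7,3',4'-penta-O-benzylcatechin | C(c1ccccc1)O[C@H]1Cc2c(OCc3ccccc3)cc(OCc3ccccc3)c([C@@H]3c4c(OCc5ccccc5)cc(OCc5ccccc5)cc4O[C@H](c4ccc(OCc5ccccc5)c(OCc5ccccc5)c4)[C@H]3OC=O)c2O[C@@H]1c1ccc(OCc2ccccc2)c(OCc2ccccc2)c1 | intermediate
15 | 5,7,3',4'-tetra-O-benzylcatechin-(4α→8)-3,5,7,3',4'-penta-O-benzylcatechin | C(c1ccccc1)O[C@H]1Cc2c(OCc3ccccc3)cc(OCc3ccccc3)c([C@@H]3c4c(OCc5ccccc5)cc(OCc5ccccc5)cc4O[C@H](c4ccc(OCc5ccccc5)c(OCc5ccccc5)c4)[C@H]3O)c2O[C@@H]1c1ccc(OCc2ccccc2)c(OCc2ccccc2)c1 | intermediate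
16 | (−)-epicatechin | O[C@@H]1Cc2c(O)cc(O)cc2O[C@@H]1c1ccc(O)c(O)c1 | starting material
17 | 5,7,3',4'-tetra-O-benzyl-(−)-epicatechin | O[C@@H]1Cc2c(OCc3ccccc3)cc(OCc3ccccc3)cc2O[C@@H]1c1ccc(OCc2ccccc2)c(OCc2ccccc2)c1 | intermediate
18 | 5,7,3',4'-tetra-O-benzyl-4β-(2-ethoxyethoxy)epicatechin | CCOCCO[C@H]1c2c(OCc3ccccc3)cc(OCc3ccccc3)cc2O[C@H](c2ccc(OCc3ccccc3)c(OCc3ccccc3)c2)[C@@H]1O | intermediate
19 | tetra-O-benzylepicatechin-(4β→8)-tetra-O-benzylcatechin-(4α→8)-penta-O-benzylcatechin, upper and middle 3-OH free | C(c1ccccc1)O[C@H]1Cc2c(OCc3ccccc3)cc(OCc3ccccc3)c([C@@H]3c4c(OCc7ccccc7)cc(OCc7ccccc7)c([C@H]5c6c(OCc7ccccc7)cc(OCc7ccccc7)cc6O[C@H](c6ccc(OCc7ccccc7)c(OCc7ccccc7)c6)[C@@H]5O)c4O[C@H](c4ccc(OCc7ccccc7)c(OCc7ccccc7)c4)[C@H]3O)c2O[C@@H]1c1ccc(OCc2ccccc2)c(OCc2ccccc2)c1 | intermediate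
20 | bis(3-O-triethylsilyl) ether of 19 (upper and middle units) | C(c1ccccc1)O[C@H]1Cc2c(OCc3ccccc3)cc(OCc3ccccc3)c([C@@H]3c4c(OCc7ccccc7)cc(OCc7ccccc7)c([C@H]5c6c(OCc7ccccc7)cc(OCc7ccccc7)cc6O[C@H](c6ccc(OCc7ccccc7)c(OCc7ccccc7)c6)[C@@H]5O[Si](CC)(CC)CC)c4O[C@H](c4ccc(OCc7ccccc7)c(OCc7ccccc7)c4)[C@H]3O[Si](CC)(CC)CC)c2O[C@@H]1c1ccc(OCc2ccccc2)c(OCc2ccccc2)c1 | intermediate
21 | 3-O-triethylsilylepicatechin-(4β→8)-3-O-triethylsilylcatechin-(4α→8)-catechin | O[C@H]1Cc2c(O)cc(O)c([C@@H]3c4c(O)cc(O)c([C@H]5c6c(O)cc(O)cc6O[C@H](c6ccc(O)c(O)c6)[C@@H]5O[Si](CC)(CC)CC)c4O[C@H](c4ccc(O)c(O)c4)[C@H]3O[Si](CC)(CC)CC)c2O[C@@H]1c1ccc(O)c(O)c1 | intermediate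
22 | tris(phenylboronate) of 21 (each ring B catechol as a 2-phenyl-1,3,2-benzodioxaborole) | O[C@H]1Cc2c(O)cc(O)c([C@@H]3c4c(O)cc(O)c([C@H]5c6c(O)cc(O)cc6O[C@H](c6ccc7OB(c8ccccc8)Oc7c6)[C@@H]5O[Si](CC)(CC)CC)c4O[C@H](c4ccc5OB(c6ccccc6)Oc5c4)[C@H]3O[Si](CC)(CC)CC)c2O[C@@H]1c1ccc2OB(c3ccccc3)Oc2c1 | intermediate
23 | hexa-O-TBS (six ring A phenols) tris(phenylboronate) of 21 | O[C@H]1Cc2c(O[Si](C)(C)C(C)(C)C)cc(O[Si](C)(C)C(C)(C)C)c([C@@H]3c4c(O[Si](C)(C)C(C)(C)C)cc(O[Si](C)(C)C(C)(C)C)c([C@H]5c6c(O[Si](C)(C)C(C)(C)C)cc(O[Si](C)(C)C(C)(C)C)cc6O[C@H](c6ccc7OB(c8ccccc8)Oc7c6)[C@@H]5O[Si](CC)(CC)CC)c4O[C@H](c4ccc5OB(c6ccccc6)Oc5c4)[C@H]3O[Si](CC)(CC)CC)c2O[C@@H]1c1ccc2OB(c3ccccc3)Oc2c1 | intermediate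
24 | hexa-O-TBS ether of 21 at the six ring A phenols, catechol hydroxyls and terminal 3-OH free | O[C@H]1Cc2c(O[Si](C)(C)C(C)(C)C)cc(O[Si](C)(C)C(C)(C)C)c([C@@H]3c4c(O[Si](C)(C)C(C)(C)C)cc(O[Si](C)(C)C(C)(C)C)c([C@H]5c6c(O[Si](C)(C)C(C)(C)C)cc(O[Si](C)(C)C(C)(C)C)cc6O[C@H](c6ccc(O)c(O)c6)[C@@H]5O[Si](CC)(CC)CC)c4O[C@H](c4ccc(O)c(O)c4)[C@H]3O[Si](CC)(CC)CC)c2O[C@@H]1c1ccc(O)c(O)c1 | intermediate
25 | dodeca-O-TBS (all phenols) ether of 21, terminal 3-OH free | O[C@H]1Cc2c(O[Si](C)(C)C(C)(C)C)cc(O[Si](C)(C)C(C)(C)C)c([C@@H]3c4c(O[Si](C)(C)C(C)(C)C)cc(O[Si](C)(C)C(C)(C)C)c([C@H]5c6c(O[Si](C)(C)C(C)(C)C)cc(O[Si](C)(C)C(C)(C)C)cc6O[C@H](c6ccc(O[Si](C)(C)C(C)(C)C)c(O[Si](C)(C)C(C)(C)C)c6)[C@@H]5O[Si](CC)(CC)CC)c4O[C@H](c4ccc(O[Si](C)(C)C(C)(C)C)c(O[Si](C)(C)C(C)(C)C)c4)[C@H]3O[Si](CC)(CC)CC)c2O[C@@H]1c1ccc(O[Si](C)(C)C(C)(C)C)c(O[Si](C)(C)C(C)(C)C)c1 | intermediate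
26 | 2-methoxybenzoic acid | COc1ccccc1C(=O)O | starting material
27 | 2-methoxycyclohexa-2,5-diene-1-carboxylic acid (racemic) | COC1=CCC=CC1C(=O)O | intermediate
28 | terminal 3-O-(2-methoxycyclohexa-2,5-diene-1-carbonyl) ester of 25 | COC1=CCC=CC1C(=O)O[C@H]1Cc2c(O[Si](C)(C)C(C)(C)C)cc(O[Si](C)(C)C(C)(C)C)c([C@@H]3c4c(O[Si](C)(C)C(C)(C)C)cc(O[Si](C)(C)C(C)(C)C)c([C@H]5c6c(O[Si](C)(C)C(C)(C)C)cc(O[Si](C)(C)C(C)(C)C)cc6O[C@H](c6ccc(O[Si](C)(C)C(C)(C)C)c(O[Si](C)(C)C(C)(C)C)c6)[C@@H]5O[Si](CC)(CC)CC)c4O[C@H](c4ccc(O[Si](C)(C)C(C)(C)C)c(O[Si](C)(C)C(C)(C)C)c4)[C@H]3O[Si](CC)(CC)CC)c2O[C@@H]1c1ccc(O[Si](C)(C)C(C)(C)C)c(O[Si](C)(C)C(C)(C)C)c1 | intermediate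
29 | terminal 3-O-(6-oxocyclohex-2-ene-1-carbonyl) ester of 25 | O=C1CCC=CC1C(=O)O[C@H]1Cc2c(O[Si](C)(C)C(C)(C)C)cc(O[Si](C)(C)C(C)(C)C)c([C@@H]3c4c(O[Si](C)(C)C(C)(C)C)cc(O[Si](C)(C)C(C)(C)C)c([C@H]5c6c(O[Si](C)(C)C(C)(C)C)cc(O[Si](C)(C)C(C)(C)C)cc6O[C@H](c6ccc(O[Si](C)(C)C(C)(C)C)c(O[Si](C)(C)C(C)(C)C)c6)[C@@H]5O[Si](CC)(CC)CC)c4O[C@H](c4ccc(O[Si](C)(C)C(C)(C)C)c(O[Si](C)(C)C(C)(C)C)c4)[C@H]3O[Si](CC)(CC)CC)c2O[C@@H]1c1ccc(O[Si](C)(C)C(C)(C)C)c(O[Si](C)(C)C(C)(C)C)c1 | intermediate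
30 | terminal 3-O-[(1S)-1-hydroxy-6-oxocyclohex-2-ene-1-carbonyl] ester of 25 | O=C1CCC=C[C@@]1(O)C(=O)O[C@H]1Cc2c(O[Si](C)(C)C(C)(C)C)cc(O[Si](C)(C)C(C)(C)C)c([C@@H]3c4c(O[Si](C)(C)C(C)(C)C)cc(O[Si](C)(C)C(C)(C)C)c([C@H]5c6c(O[Si](C)(C)C(C)(C)C)cc(O[Si](C)(C)C(C)(C)C)cc6O[C@H](c6ccc(O[Si](C)(C)C(C)(C)C)c(O[Si](C)(C)C(C)(C)C)c6)[C@@H]5O[Si](CC)(CC)CC)c4O[C@H](c4ccc(O[Si](C)(C)C(C)(C)C)c(O[Si](C)(C)C(C)(C)C)c4)[C@H]3O[Si](CC)(CC)CC)c2O[C@@H]1c1ccc(O[Si](C)(C)C(C)(C)C)c(O[Si](C)(C)C(C)(C)C)c1 | intermediate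
31 | epicatechin-(4β→8)-catechin-(4α→8)-catechin terminal 3-O-[(1S)-1-hydroxy-6-oxocyclohex-2-ene-1-carboxylate] | O=C1CCC=C[C@@]1(O)C(=O)O[C@H]1Cc2c(O)cc(O)c([C@@H]3c4c(O)cc(O)c([C@H]5c6c(O)cc(O)cc6O[C@H](c6ccc(O)c(O)c6)[C@@H]5O)c4O[C@H](c4ccc(O)c(O)c4)[C@H]3O)c2O[C@@H]1c1ccc(O)c(O)c1 | target

**Totals**
Total step count: 20. Longest linear sequence: 15 steps (steps 1, 2, 5, 6, 7, 10, 11, 12, 13, 14, 15, 17, 18, 19, 20, from (+)-catechin).

**The three steps most likely to fail**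

Step 6 is the riskiest. The ring closure may show poor facial selectivity at the cationic C4 (2,4-trans closure), the oxa-Michael addition of the hindered, electron-rich phenol may be slow or revert, and the benzhydrol may lose water early to a quinone methide that oligomerises. The fallback sets out from 6 and 8. With the same amine catalyst (benzoic acid, toluene, rt) they would undergo the well-precedented oxa-Michael/aldol condensation, which also closes ring C by the C3–C4 bond, to give (R)-5,7-bis(benzyloxy)-2-[3,4-bis(benzyloxy)phenyl]-2H-chromene-3-carbaldehyde F1. Decarbonylation with RhCl(PPh3)3 (toluene, reflux) would give (2S)-5,7-bis(benzyloxy)-2-[3,4-bis(benzyloxy)phenyl]-2H-chromene F2. Dihydroxylation (OsO4, NMO) anti to the 2-aryl group would give (2R,3S,4S)-5,7,3',4'-tetra-O-benzylflavan-3,4-diol F3. Ionisation of F3 at C4 (TMSOTf, CH2Cl2, −78 °C) in the presence of an excess of 3 as C8 nucleophile should give, by attack anti to the 3-OH, the dimer 15, where the fallback rejoins the route.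

Step 19 is the second risk. Face selection at the dienolate carbon may be insufficient (double stereodifferentiation with the large chiral ester), oxygen may be transferred to the γ-carbon, or the dienol may aromatise to a salicylate. The fallback sets out from 27. Its dianion (LDA, THF, −78 °C) would be oxidised with 2-(phenylsulfonyl)-3-phenyloxaziridine to racemic 1-hydroxy-2-methoxycyclohexa-2,5-diene-1-carboxylic acid F4. Resolution by crystallisation of a diastereomeric salt with an enantiopure amine (1-phenylethylamine or quinine, configuration to be secured by X-ray analysis) would give (S)-1-hydroxy-2-methoxycyclohexa-2,5-diene-1-carboxylic acid F5. Esterification of 25 with F5 (2,4,6-trichlorobenzoyl chloride, Et3N, DMAP, toluene) would give the terminal 3-O-[(1S)-1-hydroxy-2-methoxycyclohexa-2,5-diene-1-carbonyl] ester of 25 F6. The oxalic acid hydrolysis of step 18 would then convert F6 into 30, where the fallback rejoins the route.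

Step 7 is the third risk. Hydride may migrate instead of C3 (carboxylic acid formation), the β-aryloxy aldehyde may ring-open by retro-oxa-Michael reaction before it is oxidised, or the electron-rich rings may be oxidised. The fallback sets out from 13. Chlorite oxidation (NaClO2, NaH2PO4, 2-methyl-2-butene, t-BuOH/H2O) would give (2,3-trans-3,4-trans)-5,7-bis(benzyloxy)-2-[3,4-bis(benzyloxy)phenyl]-4-(3,5,7,3',4'-penta-O-benzylcatechin-8-yl)chromane-3-carboxylic acid F7. Coupling with N-hydroxypyridine-2-thione (DCC, CH2Cl2, dark) would give its O-acyl thiohydroxamate F8. Barton decarboxylative oxygenation (hν, O2, t-BuSH; then P(OMe)3) should deliver oxygen to the C3 radical anti to both flanking aryl groups, giving the all-trans alcohol 15 whatever the configuration at C3 of F7; the fallback rejoins the route at 15.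

**Further compounds**
F1 | step 6 | (R)-5,7-bis(benzyloxy)-2-[3,4-bis(benzyloxy)phenyl]-2H-chromene-3-carbaldehyde | O=CC1=Cc2c(OCc3ccccc3)cc(OCc3ccccc3)cc2O[C@@H]1c1ccc(OCc2ccccc2)c(OCc2ccccc2)c1
F2 | step 6 | (2S)-5,7-bis(benzyloxy)-2-[3,4-bis(benzyloxy)phenyl]-2H-chromene | C1=Cc2c(OCc3ccccc3)cc(OCc3ccccc3)cc2O[C@@H]1c1ccc(OCc2ccccc2)c(OCc2ccccc2)c1
F3 | step 6 | (2R,3S,4S)-5,7,3',4'-tetra-O-benzylflavan-3,4-diol | O[C@H]1c2c(OCc3ccccc3)cc(OCc3ccccc3)cc2O[C@H](c2ccc(OCc3ccccc3)c(OCc3ccccc3)c2)[C@H]1O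
F4 | step 19 | racemic 1-hydroxy-2-methoxycyclohexa-2,5-diene-1-carboxylic acid | COC1=CCC=CC1(O)C(=O)O
F5 | step 19 | (S)-1-hydroxy-2-methoxycyclohexa-2,5-diene-1-carboxylic acid | COC1=CCC=C[C@@]1(O)C(=O)O
F6 | step 19 | terminal 3-O-[(1S)-1-hydroxy-2-methoxycyclohexa-2,5-diene-1-carbonyl] ester of 25 | COC1=CCC=C[C@@]1(O)C(=O)O[C@H]1Cc2c(O[Si](C)(C)C(C)(C)C)cc(O[Si](C)(C)C(C)(C)C)c([C@@H]3c4c(O[Si](C)(C)C(C)(C)C)cc(O[Si](C)(C)C(C)(C)C)c([C@H]5c6c(O[Si](C)(C)C(C)(C)C)cc(O[Si](C)(C)C(C)(C)C)cc6O[C@H](c6ccc(O[Si](C)(C)C(C)(C)C)c(O[Si](C)(C)C(C)(C)C)c6)[C@@H]5O[Si](CC)(CC)CC)c4O[C@H](c4ccc(O[Si](C)(C)C(C)(C)C)c(O[Si](C)(C)C(C)(C)C)c4)[C@H]3O[Si](CC)(CC)CC)c2O[C@@H]1c1ccc(O[Si](C)(C)C(C)(C)C)c(O[Si](C)(C)C(C)(C)C)c1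
F7 | step 7 | (2,3-trans-3,4-trans)-5,7-bis(benzyloxy)-2-[3,4-bis(benzyloxy)phenyl]-4-(3,5,7,3',4'-penta-O-benzylcatechin-8-yl)chromane-3-carboxylic acid | C(c1ccccc1)O[C@H]1Cc2c(OCc3ccccc3)cc(OCc3ccccc3)c([C@@H]3c4c(OCc5ccccc5)cc(OCc5ccccc5)cc4O[C@H](c4ccc(OCc5ccccc5)c(OCc5ccccc5)c4)[C@H]3C(=O)O)c2O[C@@H]1c1ccc(OCc2ccccc2)c(OCc2ccccc2)c1
F8 | step 7 | O-acyl thiohydroxamate (2-thioxopyridin-1(2H)-yl ester) of F7 | C(c1ccccc1)O[C@H]1Cc2c(OCc3ccccc3)cc(OCc3ccccc3)c([C@@H]3c4c(OCc5ccccc5)cc(OCc5ccccc5)cc4O[C@H](c4ccc(OCc5ccccc5)c(OCc5ccccc5)c4)[C@H]3C(=O)ON3C=CC=CC3=S)c2O[C@@H]1c1ccc(OCc2ccccc2)c(OCc2ccccc2)c1
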